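## Structural features

The target is a cyclopent-2-enone in which every ring carbon is substituted: C1 is the carbonyl, C2 carries a (Z)-pent-2-enyl group, C3 a seven-methylene chain ending in a methyl ester, C4 a secondary hydroxyl and C5 a bromine. C4 and C5 are adjacent stereocentres with hydroxyl and bromine trans. In this ring numbering they are 4R and 5S; the systematic name numbers from the chain-bearing carbon and reads 4S,5R for the same atoms. The SMILES of target, precursor and alternative products were checked against this assignment and are mutually consistent. The C4–C5–C1 segment is an α-bromo-β-hydroxy ketone: base would close it to an epoxide or start Favorskii and retro-aldol chemistry, whereas dehydration is blocked because it would create a cyclopentadienone. The side-chain alkene is Z and skipped relative to the enone, so strong acid or base can move it into conjugation, and the remote methyl ester restricts the use of hydride and hydroxide. C5 is epimerisable through the enol, so the centre that must be controlled absolutely is C4. The real difficulty is to set it on a fully substituted, acid- and base-sensitive ring without protecting groups. The key step uses the fact that C4(OH)–C5(Br)–C1(=O) is an aldol retron flanked by the C2=C3 alkene. Opening C4–C5 gives an acyclic Z keto-enal whose bromo-enol, alkene and protonated aldehyde make up a pentadienyl cation ready for 4π closure.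

## Logic of the disconnections

15 to 14. The ring bond C4–C5 is cut in the aldol sense. It lies between the two stereocentres and is the only ring bond whose formation creates both from achiral material. The gain is loss of the ring and of all stereocentres, since 14 is acyclic and achiral. The forward step must close a cis-disposed aldehyde and bromoacetyl group with absolute control at C4 from an external chiral acid, without loss of HBr or water.

14 to 12 (through 13). No skeletal bond is cut. The aldehyde carbon is raised to the carboxyl level and its oxygen is tied to C1 as an enol ester. 14 is too labile to carry through several steps, whereas 12 locks the cis geometry in a ring, masks the bromomethyl ketone as a bromo-enol ester and can be purified and stored. 14 is therefore released only one step before use, from the ring tautomer 13 of the very bromo-enol that the closure needs. The forward step must be a half-reduction that distinguishes the enol lactone from the remote methyl ester and stops at the lactol.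

12 to 10 (through 11). The enol C–O bond of the lactone (ring oxygen to the future C1) is cut, giving a carboxylic acid next to a 1-bromoalkyne. The carboxyl group thus delivers the ketone oxygen to the correct alkyne carbon, and the bromine is already on the future C5. The forward step needs 5-exo-dig closure in preference to 6-endo-dig, and cleavage of the tert-butyl ester with the methyl ester left intact.

10 to 9. The C(sp)–Br bond is exchanged for C(sp)–Si. A bromoalkyne would not survive a palladium/copper coupling, while the silyl group protects the terminus during the coupling and is the direct precursor of the bromide. The forward step must brominate the alkyne terminus only, in the presence of the Z alkene.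

9 to 7 and 8. The C(sp2)–C(sp) bond between the future C2 and C1 is cut. This splits off the two-carbon C1–C5 unit as a commercial alkyne and leaves an enol triflate. The coupling must work at a tetrasubstituted alkene with retention of geometry.

7 to 6. The enol O–S bond is cut. The geometry of the tetrasubstituted alkene is reduced to the geometry of a chelated β-keto ester enolate. The forward step must sulfonylate on oxygen with the sulfonate cis to the ester.

6 to 4 and 5. The bond between the future C3 and the first methylene of the ester chain is cut. The chain arrives from a commercial bromide with its methyl ester in place, at the most acidic carbon of 4. The forward step must be a mono-C-alkylation that does not move the Z alkene.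

4 to 1 and 2. The bond between the ketone carbon (future C2) and the α-carbon (future C3) is cut. The commercial Z acid 1 supplies the pentenyl group with its alkene geometry. The alcohol that opens 3 supplies an ester orthogonal to the methyl ester. Acylation and alcoholysis must proceed without β,γ to α,β migration of the alkene.

## Other disconnections considered

Alternative 1: The cut is the C2–C3 ring bond. In the forward sense the silyl enol ether A2, which already carries the C4 silyloxy stereocentre and an internal alkyne, would be treated with Ph3PAuCl/AgSbF6. Monovalent gold activates the alkyne, C2 of the enol ether attacks C3 in a 5-exo-dig Conia-ene closure, and DBU in the same flask would move the exocyclic alkene into the ring to give A1.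
- In favour: addition of a silyl enol ether to a gold-activated alkyne is well-documented ring-forming chemistry, and the medium is neutral and tolerant of the ester. C4 would be fixed beforehand by standard asymmetric propargylic alcohol chemistry, so the absolute configuration would not depend on an untested catalyst–substrate match. On this point, and in the quality of its precedent, it is the better plan.
- Against: A2 requires enolisation of a β-silyloxy ketone towards C2 and away from C5, where elimination of the silyloxy group threatens. The alkyne is internal and should close more slowly than the terminal alkynes for which the reaction is best known. The base-mediated alkene shift must stop at the ring without disturbing the skipped Z alkene. A1 still lacks the bromine, so C5 bromination through the kinetic enolate and desilylation add two steps after ring closure. The C4 descriptor of A1 is S only because priorities change when C5 carries no bromine; the spatial arrangement is that of 15.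
- Comparison: both plans close the five-membered ring in one catalytic step from an acyclic precursor and are equal in that respect. The alternative creates no stereocentre in its key step where the chosen closure creates two, and it is longer by protection, bromination and deprotection. Mechanistically it is the safer closure.

Alternative 2: The cut is the C1–C5 bond. LiN(SiMe3)2 would deprotonate the tert-butyl acetate terminus of diester A4 at C5, and the enolate would add to the conjugated methyl ester carbon C1 (Dieckmann condensation) to give the β-keto ester A3. Acidolysis of the tert-butyl ester, decarboxylative bromination and desilylation would follow.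
- In favour: every reaction type is classical, and the five-membered ring should form in preference to attack on the remote chain ester. C4 would come from established asymmetric acetate-aldol chemistry. C5 settles trans under thermodynamic control exactly as in the chosen plan, so the two are equal in how C5 is controlled.
- Against: the C5 enolate of A4 has the C4 silyloxy group in the β-position and can expel it (E1cB) faster than it attacks a tetrasubstituted, conjugated and therefore deactivated ester. The Z geometry places the C1 ester next to the C4 oxygen, so any loss of the silyl group leads to a butenolide. The tert-butyl ester must be cleaved without loss of the silyl ether, and bromodecarboxylation risks double bromination.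
- Comparison: the Dieckmann route is mechanistically more conventional and its absolute stereocontrol more predictable, which is a real advantage. It needs three operations after ring closure and a protecting group, whereas the chosen closure ends at the target. Structurally it forms the ring at a bond remote from C4, so the stereocentre must survive a strongly basic step while standing β to a carbanion.

Alternative 3: The cut is the C3–C4 bond together with the C5–Br bond. MgBr2·OEt2 would trigger Nazarov cyclisation of the axially chiral allenyl vinyl ketone A6, drawn with the aR axis that a steric model of torquoselection calls for. The central allene carbon C3 bonds to the silyloxy-bearing vinyl terminus C4, bromide intercepts the oxyallyl cation at C5, and protonation of the dienolate at the former allene terminus leaves the C2=C3 alkene of A5. Desilylation would complete the synthesis.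
- In favour: it is the most convergent of all the plans, forming the ring, a carbon–carbon bond, the carbon–bromine bond and both stereocentres in one operation. That is one bond more than the chosen key step, and on bond economy it is the better plan. Axis-to-centre chirality transfer in allene Nazarov closures is a recognised principle.
- Against: A6 must be made and kept enantiomerically pure although bromide can add reversibly to an allenyl ketone and erase the axis. Its β-silyloxy enone is a vinylogous silyl ester that Lewis acids cleave. Bromide must be captured at C5 and not at C2, and the dienolate must be protonated at the exocyclic carbon. Fluoride desilylation of an α-bromo-β-silyloxy ketone invites epoxide formation.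
- Comparison: both plans rest on a conrotatory 4π closure of a pentadienyl cation and on the trans preference at C4/C5, and are equal there. The chosen plan is better in that its precursor is achiral and made from a β-keto ester in a few standard steps, that absolute control comes from a catalyst and not from a labile stereogenic axis, and that no protecting group has to be removed from the bromohydrin.

Key step: step 8

Remark on the chemistry: the absolute sense of induction of the phosphoramide cannot be predicted with confidence; the (R)-catalyst is written, and the (S)-catalyst takes its place should the closure favour the other antipode.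

## Route

Step 1
Reactants: 1 (3Z)-hex-3-enoic acid; 2 Meldrum's acid
Product: 4 tert-butyl (5Z)-3-oxooct-5-enoate, via acyl Meldrum's acid 3 (not isolated)
Conditions: DCC, DMAP, CH2Cl2, 0 °C → rt; filter, acid wash; then t-BuOH, toluene, 80 °C
Reagents that add atoms: tert-butanol, CC(C)(C)O
Why: Carbodiimide-mediated C-acylation of Meldrum's acid gives 3, which on heating loses acetone and carbon dioxide to an acyl ketene that tert-butanol traps as the β-keto ester; no stereocentre is formed, and the neutral thermal conditions should leave the Z alkene, one methylene away from the new ketone, out of conjugation.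

Step 2
Reactants: 4 tert-butyl (5Z)-3-oxooct-5-enoate; 5 methyl 8-bromooctanoate
Product: 6 tert-butyl (5Z)-2-(8-methoxy-8-oxooctyl)-3-oxooct-5-enoate
Conditions: NaH, THF–DMF, 0 °C; then 5, NaI (cat.), 50 °C
Reagents that add atoms: none
Why: Iodide-assisted SN2 C-alkylation of the stabilised sodium enolate of a β-keto ester with a primary bromide; deprotonation between the two carbonyl groups is so much easier than at the allylic C4 methylene that the Z alkene should stay in place, and the new stereocentre is racemic and is erased in step 3.

Step 3
Reactants: 6 tert-butyl (5Z)-2-(8-methoxy-8-oxooctyl)-3-oxooct-5-enoate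
Product: 7 tert-butyl (2Z,5Z)-2-(8-methoxy-8-oxooctyl)-3-[(trifluoromethanesulfonyl)oxy]octa-2,5-dienoate
Conditions: NaH, CH2Cl2, 0 °C; Tf2O, −78 → 0 °C
Reagents that add atoms: trifluoromethanesulfonic anhydride, O=S(=O)(OS(=O)(=O)C(F)(F)F)C(F)(F)F
Why: O-sulfonylation of the β-keto ester enolate; in a non-coordinating solvent sodium bridges the enolate and ester oxygens, so the triflate should end cis to the tert-butyl ester (2Z), which is the geometry the later lactonisation needs.

Step 4
Reactants: 7 tert-butyl (2Z,5Z)-2-(8-methoxy-8-oxooctyl)-3-[(trifluoromethanesulfonyl)oxy]octa-2,5-dienoate; 8 ethynyltrimethylsilane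
Product: 9 tert-butyl (2Z)-2-(8-methoxy-8-oxooctyl)-3-[(2Z)-pent-2-en-1-yl]-5-(trimethylsilyl)pent-2-en-4-ynoate
Conditions: Pd(PPh3)2Cl2 (5 mol %), CuI (10 mol %), Et3N, THF, rt
Reagents that add atoms: none
Why: Sonogashira coupling of an electron-poor enol triflate (oxidative addition to zerovalent palladium, transmetalation from the copper acetylide, reductive elimination) proceeds with retention of alkene geometry at room temperature, so the alkyne stays cis to the ester.

Step 5
Reactants: 9 tert-butyl (2Z)-2-(8-methoxy-8-oxooctyl)-3-[(2Z)-pent-2-en-1-yl]-5-(trimethylsilyl)pent-2-en-4-ynoate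
Product: 10 tert-butyl (2Z)-5-bromo-2-(8-methoxy-8-oxooctyl)-3-[(2Z)-pent-2-en-1-yl]pent-2-en-4-ynoate
Conditions: NBS, AgNO3 (10 mol %), acetone, rt, dark
Reagents that add atoms: N-bromosuccinimide, O=C1CCC(=O)N1Br
Why: Silver-nitrate-catalysed bromodesilylation, in which the silver acetylide formed from the silylalkyne is brominated by NBS; in the dark and without a radical initiator the isolated Z alkene and the doubly allylic methylene should not compete.

Step 6
Reactants: 10 tert-butyl (2Z)-5-bromo-2-(8-methoxy-8-oxooctyl)-3-[(2Z)-pent-2-en-1-yl]pent-2-en-4-ynoate
Product: 12 methyl 8-[(5Z)-5-(bromomethylidene)-2-oxo-4-[(2Z)-pent-2-en-1-yl]-2,5-dihydrofuran-3-yl]octanoate, via bromoenynoic acid 11 (not isolated)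
Conditions: TFA, CH2Cl2, 0 °C → rt; evaporate; Ag2CO3 (10 mol %), MeCN, rt
Reagents that add atoms: none
Why: Acidolysis of the tert-butyl ester (methyl ester untouched) frees acid 11, whose carboxylate adds anti across the silver-activated bromoalkyne in a 5-exo-dig lactonisation at the carbon remote from bromine, the mode favoured both by the polarisation of a 1-bromoalkyne and by silver catalysis of (Z)-2-en-4-ynoic acids; the lactone now fixes the cis relation of the future aldehyde and ketone.

Step 7
Reactants: 12 methyl 8-[(5Z)-5-(bromomethylidene)-2-oxo-4-[(2Z)-pent-2-en-1-yl]-2,5-dihydrofuran-3-yl]octanoate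
Product: 14 methyl (9Z,12Z)-10-(2-bromoacetyl)-9-formylpentadeca-9,12-dienoate, via bromomethylidene lactol 13 (not isolated)
Conditions: i-Bu2AlH (1.05 equiv), CH2Cl2, −78 °C; MeOH, aq. potassium sodium tartrate, −78 → 0 °C; used at once
Reagents that add atoms: none
Why: Half-reduction of a lactone to the lactol: the enol lactone carbonyl is more electrophilic and more Lewis basic than the remote methyl ester, so one equivalent of hydride at −78 °C should give the aluminium lactolate of 13, which on work-up opens to the aldehyde and the bromo-enol and ketonises to 14 with the 9Z geometry inherited from the ring.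

Step 8
Reactants: 14 methyl (9Z,12Z)-10-(2-bromoacetyl)-9-formylpentadeca-9,12-dienoate
Product: 15 methyl 8-[(4S,5R)-4-bromo-5-hydroxy-3-oxo-2-[(2Z)-pent-2-en-1-yl]cyclopent-1-en-1-yl]octanoate
Conditions: (R)-3,3′-bis(2,4,6-triisopropylphenyl)-1,1′-binaphthyl-2,2′-diyl N-(trifluoromethanesulfonyl)phosphoramide (10 mol %), toluene, 5 Å MS, −20 → 0 °C
Reagents that add atoms: none
Why: Proposed new method: the strong chiral acid protonates the aldehyde oxygen and catalyses enolisation of the ketone towards the bromomethyl group, its only α-position, so that C5, C1, C2, C3 and C4 become a 1,4-dihydroxypentadienyl cation paired with the phosphoramide anion; thermal conrotatory 4π closure joins C4 to C5, and loss of the hydroxyl proton from the resulting hydroxyallyl cation gives the enone. The closest known reaction type is the ring-forming stage of the Piancatelli rearrangement of 2-furylcarbinols, whose amine-terminated variants have been made enantioselective with BINOL-derived phosphoric acids and N-triflylphosphoramides; a halogen on the cation terminus, a hydroxyl in place of the amine as the hydrogen-bonding handle, and entry from a preformed keto-enal are the untested elements. The five-membered ring closes by 4π electrocyclisation, which is equally a 5-(enolexo)-exo-trig aldol addition. C4 is set under catalyst control: the anion, hydrogen-bonded to the two hydroxyl groups, selects one helical sense of the cation and therefore one direction of conrotation. C5 follows from conrotation of a cation whose bromine and C4 oxygen both point outwards, which places Br trans to OH, and because C5 is an enolisable α-bromo ketone centre it also converges on the trans isomer thermodynamically. The step needs chemoselective enolisation (secured by the fully substituted C2), a cis arrangement of the two carbonyl arms (secured by the tetrasubstituted 9Z alkene inherited from lactone 12) and no dehydration (which would require an antiaromatic cyclopentadienone). Low temperature, molecular sieves and a non-polar solvent are chosen to keep the ion pair tight and to disfavour vinylogous enolisation into the skipped diene and aromatisation to a furan with loss of HBr.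

## Compound list

1 | (3Z)-hex-3-enoic acid | CC/C=C\CC(=O)O | starting material
2 | Meldrum's acid (2,2-dimethyl-1,3-dioxane-4,6-dione) | CC1(C)OC(=O)CC(=O)O1 | starting material
3 | 5-[(3Z)-1-hydroxyhex-3-en-1-ylidene]-2,2-dimethyl-1,3-dioxane-4,6-dione (acyl Meldrum's acid, enol form) | CC/C=C\CC(O)=C1C(=O)OC(C)(C)OC1=O | intermediate (not isolated)
4 | tert-butyl (5Z)-3-oxooct-5-enoate | CC/C=C\CC(=O)CC(=O)OC(C)(C)C | intermediate
5 | methyl 8-bromooctanoate | COC(=O)CCCCCCCBr | starting material
6 | tert-butyl (5Z)-2-(8-methoxy-8-oxooctyl)-3-oxooct-5-enoate (racemic at C2) | CC/C=C\CC(=O)C(CCCCCCCC(=O)OC)C(=O)OC(C)(C)C | intermediate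
7 | tert-butyl (2Z,5Z)-2-(8-methoxy-8-oxooctyl)-3-[(trifluoromethanesulfonyl)oxy]octa-2,5-dienoate | CC/C=C\C/C(OS(=O)(=O)C(F)(F)F)=C(\CCCCCCCC(=O)OC)C(=O)OC(C)(C)C | intermediate
8 | ethynyltrimethylsilane | C#C[Si](C)(C)C | starting material
9 | tert-butyl (2Z)-2-(8-methoxy-8-oxooctyl)-3-[(2Z)-pent-2-en-1-yl]-5-(trimethylsilyl)pent-2-en-4-ynoate | CC/C=C\C/C(C#C[Si](C)(C)C)=C(\CCCCCCCC(=O)OC)C(=O)OC(C)(C)C | intermediate
10 | tert-butyl (2Z)-5-bromo-2-(8-methoxy-8-oxooctyl)-3-[(2Z)-pent-2-en-1-yl]pent-2-en-4-ynoate | CC/C=C\C/C(C#CBr)=C(\CCCCCCCC(=O)OC)C(=O)OC(C)(C)C | intermediate
11 | (2Z)-5-bromo-2-(8-methoxy-8-oxooctyl)-3-[(2Z)-pent-2-en-1-yl]pent-2-en-4-ynoic acid | CC/C=C\C/C(C#CBr)=C(\CCCCCCCC(=O)OC)C(=O)O | intermediate (not isolated)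
12 | methyl 8-[(5Z)-5-(bromomethylidene)-2-oxo-4-[(2Z)-pent-2-en-1-yl]-2,5-dihydrofuran-3-yl]octanoate | CC/C=C\CC1=C(CCCCCCCC(=O)OC)C(=O)O/C1=C\Br | intermediate
13 | methyl 8-[(5Z)-5-(bromomethylidene)-2-hydroxy-4-[(2Z)-pent-2-en-1-yl]-2,5-dihydrofuran-3-yl]octanoate (racemic lactol, formed as its aluminium alkoxide) | CC/C=C\CC1=C(CCCCCCCC(=O)OC)C(O)O/C1=C\Br | intermediate (not isolated)
14 | methyl (9Z,12Z)-10-(2-bromoacetyl)-9-formylpentadeca-9,12-dienoate | O=C(CBr)/C(C/C=C\CC)=C(\C=O)CCCCCCCC(=O)OC | intermediate
15 | methyl 8-[(4S,5R)-4-bromo-5-hydroxy-3-oxo-2-[(2Z)-pent-2-en-1-yl]cyclopent-1-en-1-yl]octanoate | CC/C=C\CC1=C(CCCCCCCC(=O)OC)[C@@H](O)[C@H](Br)C1=O | target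

## Step count and least certain steps

Total step count: 8. Longest linear sequence: 8 steps (1 to 15; compounds 2, 5 and 8 enter directly).

**Step 8 (key step, proposed new method).**
- What may go wrong: facial discrimination by the chiral anion may be poor, because the cation offers only two hydroxyl groups as anchoring points. A racemic background closure may run without the catalyst, or already during the work-up of step 7. The cyclic hemiacetal may lose water and then HBr, aromatising to a furan. Vinylogous enolisation may pull the skipped diene into conjugation. Retro-aldol may erode the product on prolonged exposure to the acid.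
- Fallback, established reactions only, leaving the route at 9 and rejoining it at 15:
  - K2CO3 in MeOH removes the silyl group of 9 to give the terminal enyne ester F1.
  - TFA frees the enynoic acid F2, which Ag2CO3 cyclises (5-exo-dig) to the 5-methylidene butenolide F3.
  - One equivalent of i-Bu2AlH at −78 °C gives the lactol F4, which opens on work-up to the methyl keto-enal F5.
  - In pH 8 phosphate buffer F5 undergoes the long-known aldol ring closure of cis-4-oxo-2-enals to the racemic hydroxy-enone F6.
  - Lipase-catalysed acetylation (Candida antarctica lipase B, vinyl acetate, t-BuOMe) is expected, by analogy with simpler 4-hydroxycyclopent-2-enones and the empirical size rule for lipases, to leave the (S)-alcohol F7 and turn its antipode into the (R)-acetate F8, which is removed by chromatography.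
  - Et3SiCl/imidazole gives the silyl ether F9.
  - LiN(SiMe3)2 in THF at −78 °C forms the cross-conjugated C5 enolate, and NBS should brominate it anti to the silyloxy group to give the bromo silyl ether F10.
  - HF·pyridine in THF at 0 °C releases 15.

**Step 7.**
- What may go wrong: hydride may also attack the remote methyl ester. The aluminium lactolate may collapse at low temperature, which would expose the aldehyde to over-reduction or allow an uncontrolled racemic aldol closure through the aluminium bromo-enolate.
- Fallback, leaving at 10 and rejoining at 14: TFA converts 10 into acid 11. Isobutyl chloroformate and N-methylmorpholine give the mixed anhydride F11, which NaBH4 at −15 °C reduces to the allylic alcohol F12 without touching the methyl ester. MnO2 oxidises F12 to the enynal F13. Gold-catalysed hydration of the 1-bromoalkyne ((Ph3P)AuNTf2, wet dioxane), assisted by the neighbouring aldehyde oxygen, gives lactol 13 and hence 14. The aldehyde level is thus reached by oxidation of an alcohol, and no hydride meets the enol lactone.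

**Step 6.**
- What may go wrong: 6-endo-dig closure may compete and give a pyranone. The acid may shift the skipped diene. The bromoalkyne may degrade under silver catalysis.
- Fallback, leaving at 7 and rejoining at 12: Stille coupling of 7 with tributyl(1-ethoxyvinyl)stannane (Pd(PPh3)4, LiCl, dioxane, 80 °C) gives the ethoxydiene F14. NBS in wet THF at 0 °C converts the enol ether into the bromomethyl ketone F15. TFA removes the tert-butyl group, and the keto acid is obtained as its ring tautomer, the pseudo-acid F16. P2O5 in CH2Cl2 dehydrates F16 to 12. The lactone C–O bond is then formed by ring–chain tautomerism of a ketone and not by addition to an alkyne, so no 6-endo pathway exists.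

**Step 3.**
- What may go wrong: geometric control may be lost in the O-sulfonylation if the sodium chelate is not maintained. Deprotonation at the allylic methylene may lead to a dienyl triflate.
- Fallback, leaving at 6 and rejoining at 9: TsCl with TMEDA and LiCl in MeCN, where lithium chelation of the neutral keto ester directs sulfonylation to the Z enol, gives the enol tosylate F17. This is stable to chromatography, so a minor geometric isomer can be removed. F17 is coupled with 8 under copper-free conditions (PdCl2(MeCN)2, 2-dicyclohexylphosphino-2′,4′,6′-triisopropylbiphenyl, Cs2CO3, MeCN, 60 °C) to give 9.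

## Further compounds

F1 | step 8 | tert-butyl (2Z)-2-(8-methoxy-8-oxooctyl)-3-[(2Z)-pent-2-en-1-yl]pent-2-en-4-ynoate | CC/C=C\C/C(C#C)=C(\CCCCCCCC(=O)OC)C(=O)OC(C)(C)C
F2 | step 8 | (2Z)-2-(8-methoxy-8-oxooctyl)-3-[(2Z)-pent-2-en-1-yl]pent-2-en-4-ynoic acid | CC/C=C\C/C(C#C)=C(\CCCCCCCC(=O)OC)C(=O)O
F3 | step 8 | methyl 8-[5-methylidene-2-oxo-4-[(2Z)-pent-2-en-1-yl]-2,5-dihydrofuran-3-yl]octanoate | CC/C=C\CC1=C(CCCCCCCC(=O)OC)C(=O)OC1=C
F4 | step 8 | methyl 8-[2-hydroxy-5-methylidene-4-[(2Z)-pent-2-en-1-yl]-2,5-dihydrofuran-3-yl]octanoate (racemic lactol) | CC/C=C\CC1=C(CCCCCCCC(=O)OC)C(O)OC1=C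
F5 | step 8 | methyl (9Z,12Z)-10-acetyl-9-formylpentadeca-9,12-dienoate | CC(=O)/C(C/C=C\CC)=C(\C=O)CCCCCCCC(=O)OC
F6 | step 8 | methyl 8-[5-hydroxy-3-oxo-2-[(2Z)-pent-2-en-1-yl]cyclopent-1-en-1-yl]octanoate (racemic) | CC/C=C\CC1=C(CCCCCCCC(=O)OC)C(O)CC1=O
F7 | step 8 | methyl 8-[(5S)-5-hydroxy-3-oxo-2-[(2Z)-pent-2-en-1-yl]cyclopent-1-en-1-yl]octanoate | CC/C=C\CC1=C(CCCCCCCC(=O)OC)[C@@H](O)CC1=O
F8 | step 8 | methyl 8-[(5R)-5-acetoxy-3-oxo-2-[(2Z)-pent-2-en-1-yl]cyclopent-1-en-1-yl]octanoate | CC/C=C\CC1=C(CCCCCCCC(=O)OC)[C@H](OC(C)=O)CC1=O
F9 | step 8 | methyl 8-[(5S)-3-oxo-2-[(2Z)-pent-2-en-1-yl]-5-(triethylsilyloxy)cyclopent-1-en-1-yl]octanoate | CC/C=C\CC1=C(CCCCCCCC(=O)OC)[C@@H](O[Si](CC)(CC)CC)CC1=O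
F10 | step 8 | methyl 8-[(4S,5R)-4-bromo-3-oxo-2-[(2Z)-pent-2-en-1-yl]-5-(triethylsilyloxy)cyclopent-1-en-1-yl]octanoate | CC/C=C\CC1=C(CCCCCCCC(=O)OC)[C@@H](O[Si](CC)(CC)CC)[C@H](Br)C1=O
F11 | step 7 | (2Z)-5-bromo-2-(8-methoxy-8-oxooctyl)-3-[(2Z)-pent-2-en-1-yl]pent-2-en-4-ynoic isobutyl carbonic anhydride | CC/C=C\C/C(C#CBr)=C(\CCCCCCCC(=O)OC)C(=O)OC(=O)OCC(C)C
F12 | step 7 | methyl (9Z,12Z)-10-(bromoethynyl)-9-(hydroxymethyl)pentadeca-9,12-dienoate | CC/C=C\C/C(C#CBr)=C(\CCCCCCCC(=O)OC)CO
F13 | step 7 | methyl (9Z,12Z)-10-(bromoethynyl)-9-formylpentadeca-9,12-dienoate | CC/C=C\C/C(C#CBr)=C(\CCCCCCCC(=O)OC)C=O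
F14 | step 6 | tert-butyl (2Z,5Z)-3-(1-ethoxyethenyl)-2-(8-methoxy-8-oxooctyl)octa-2,5-dienoate | CC/C=C\C/C(C(=C)OCC)=C(\CCCCCCCC(=O)OC)C(=O)OC(C)(C)C
F15 | step 6 | tert-butyl (2Z,5Z)-3-(2-bromoacetyl)-2-(8-methoxy-8-oxooctyl)octa-2,5-dienoate | CC/C=C\C/C(C(=O)CBr)=C(\CCCCCCCC(=O)OC)C(=O)OC(C)(C)C
F16 | step 6 | methyl 8-[5-(bromomethyl)-5-hydroxy-2-oxo-4-[(2Z)-pent-2-en-1-yl]-2,5-dihydrofuran-3-yl]octanoate (racemic pseudo-acid) | CC/C=C\CC1=C(CCCCCCCC(=O)OC)C(=O)OC1(O)CBr
F17 | step 3 | tert-butyl (2Z,5Z)-2-(8-methoxy-8-oxooctyl)-3-[(4-methylbenzenesulfonyl)oxy]octa-2,5-dienoate | CC/C=C\C/C(OS(=O)(=O)c1ccc(C)cc1)=C(\CCCCCCCC(=O)OC)C(=O)OC(C)(C)C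
A1 | alternative 1 | methyl 8-[(5S)-5-(tert-butyldimethylsilyloxy)-3-oxo-2-[(2Z)-pent-2-en-1-yl]cyclopent-1-en-1-yl]octanoate | CC/C=C\CC1=C(CCCCCCCC(=O)OC)[C@@H](O[Si](C)(C)C(C)(C)C)CC1=O
A2 | alternative 1 | methyl (10S,12Z,15Z)-10,12-bis(tert-butyldimethylsilyloxy)octadeca-12,15-dien-8-ynoate | CC/C=C\C/C=C(/C[C@H](O[Si](C)(C)C(C)(C)C)C#CCCCCCCC(=O)OC)O[Si](C)(C)C(C)(C)C
A3 | alternative 2 | tert-butyl (1S,2S)-2-(tert-butyldimethylsilyloxy)-3-(8-methoxy-8-oxooctyl)-5-oxo-4-[(2Z)-pent-2-en-1-yl]cyclopent-3-ene-1-carboxylate | CC/C=C\CC1=C(CCCCCCCC(=O)OC)[C@@H](O[Si](C)(C)C(C)(C)C)[C@H](C(=O)OC(C)(C)C)C1=O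
A4 | alternative 2 | 6-tert-butyl 1-methyl (2Z,4S)-4-(tert-butyldimethylsilyloxy)-3-(8-methoxy-8-oxooctyl)-2-[(2Z)-pent-2-en-1-yl]hex-2-enedioate | COC(=O)/C(C/C=C\CC)=C(/CCCCCCCC(=O)OC)[C@@H](O[Si](C)(C)C(C)(C)C)CC(=O)OC(C)(C)C
A5 | alternative 3 | methyl 8-[(4S,5R)-4-bromo-3-oxo-2-[(2Z)-pent-2-en-1-yl]-5-(triisopropylsilyloxy)cyclopent-1-en-1-yl]octanoate | CC/C=C\CC1=C(CCCCCCCC(=O)OC)[C@@H](O[Si](C(C)C)(C(C)C)C(C)C)[C@H](Br)C1=O
A6 | alternative 3 | methyl (aR,12E)-11-oxo-10-[(2Z)-pent-2-en-1-yl]-13-(triisopropylsilyloxy)trideca-8,9,12-trienoate | [H]C(CCCCCCC(=O)OC)=[C@@]=C(C/C=C\CC)C(=O)/C=C/O[Si](C(C)C)(C(C)C)C(C)C
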